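**Retrosynthetic overview**

1. The acyl acetal comes from acylation of the iridoid-type lactol 29, which forms from 1,5-dialdehyde 27 (ring C last).
2. 27 derives from keto triester 20; ring B, quaternary C13 and C12 are set by an intramolecular Michael addition of the C5 ester dienolate onto the ring D alkylidene β-keto ester 19.
3. Ring D (19) closes by intramolecular Knoevenagel condensation of cyclopentanone 18; the two side chains come from a Z-selective Wittig reaction and an enolate alkylation.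
4. Quaternary C1 is set on the monocyclic enone 10 by Me2CuLi addition anti to the C2 substituent, with trapping of the regiodefined enolate (13).
5. Ring A (10) comes from the key fragment union, an organocatalytic intermolecular Michael addition of succinaldehyde to nitroacrylate 3 (C1–C2 bond), followed by Henry closure. Ring order: A → D → B → C.

Assumption (atom labels, taken from the target and used in all names): C1 = quaternary C(CH3)(CO2Me); C2 = allylic bridgehead CH; C3=C4 = ring CH=CH; C5 = enol-ether ring carbon; C6 = O–CH=; O7; C8 = acetal CH; C9 = adjacent ring-fusion CH; C10/C11 = CH2CH2; C12 = ring-fusion CH next to C1; C13 = quaternary carbon; C14 = bridging CH2. Ring A = C1/C2/C14/C13/C12, ring B = C2–C5/C13/C14, ring C = dihydropyran, ring D = C9–C13. "A/B/D tricycle" means the tricyclo[5.3.1.0^{1,5}]undec-8-ene carbocycle of the target. Target configuration from the SMILES: 1R,2S,8S,9R,12R,13S.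

**Route**

Step 1
Reactants: 1 tert-butyl acrylate
Product: 2 tert-butyl 2-iodo-3-nitropropanoate
Conditions: N2O4, I2, Et2O, 0 °C → rt
Reagents that add atoms: dinitrogen tetroxide [O-][N+](=O)[N+](=O)[O-]; iodine II
Why: Iodonitration of the acrylate (NO2 adds to the terminus, iodine is captured at the α-carbon) places the nitro group at C3, and no stereocentre is retained.

Step 2
Reactants: 2 tert-butyl 2-iodo-3-nitropropanoate
Product: 3 tert-butyl (E)-3-nitroprop-2-enoate
Conditions: NaOAc, Et2O, 0 °C → rt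
Reagents that add atoms: none
Why: E1cB dehydroiodination gives the thermodynamically favoured (E)-nitroacrylate.

Step 3
Reactants: 4 2,5-dimethoxytetrahydrofuran
Product: 5 butanedial (succinaldehyde)
Conditions: H2O, 90 °C; then CH2Cl2 extraction and distillation, used fresh
Reagents that add atoms: water O
Why: Hydrolysis of the cyclic bis-acetal liberates the dialdehyde.

Step 4
Reactants: 3 tert-butyl (E)-3-nitroprop-2-enoate; 5 butanedial
Product: 7 tert-butyl (1S,2R,5R)-2-formyl-4-hydroxy-5-nitrocyclopentane-1-carboxylate (C4 carbinol epimers), via Michael adduct 6 (not isolated)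
Conditions: (R)-2-[diphenyl(trimethylsilyloxy)methyl]pyrrolidine (10 mol %), 4-nitrophenol (10 mol %), MeCN, rt; then i-Pr2NEt, rt, 12 h
Reagents that add atoms: none
Why: Hayashi–Jørgensen enamine Michael addition joins the two fragments at C1–C2 with the catalyst fixing the ester-bearing carbon C1 as S, after which an intramolecular Henry (nitro-aldol) reaction closes ring A and the amine base epimerises the α-formyl carbon C2 to the thermodynamic all-trans (2R) arrangement.

Step 5
Reactants: 7 tert-butyl (1S,2R,5R)-2-formyl-4-hydroxy-5-nitrocyclopentane-1-carboxylate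
Product: 8 tert-butyl (1S,2R,5R)-2-(dimethoxymethyl)-4-hydroxy-5-nitrocyclopentane-1-carboxylate (C4 epimers)
Conditions: HC(OMe)3, CSA (cat.), MeOH, rt; chromatography
Reagents that add atoms: trimethyl orthoformate COC(OC)OC
Why: Acid-catalysed acetalisation masks the aldehyde and freezes C2, and the minor C2-epimeric diastereomer is removed here so that C2 is configurationally pure before C1 is flattened.

Step 6
Reactants: 8 tert-butyl (1S,2R,5R)-2-(dimethoxymethyl)-4-hydroxy-5-nitrocyclopentane-1-carboxylate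
Product: 9 tert-butyl (5R)-5-(dimethoxymethyl)-3-hydroxycyclopent-1-ene-1-carboxylate (C3 epimers)
Conditions: DBU, MeCN, 0 °C → rt
Reagents that add atoms: none
Why: E1cB elimination of nitrous acid from the β-nitro ester gives the conjugated cyclopentene ester without touching C2.

Step 7
Reactants: 9 tert-butyl (5R)-5-(dimethoxymethyl)-3-hydroxycyclopent-1-ene-1-carboxylate
Product: 10 tert-butyl (5R)-5-(dimethoxymethyl)-3-oxocyclopent-1-ene-1-carboxylate
Conditions: Dess–Martin periodinane, NaHCO3, CH2Cl2, 0 °C → rt; used promptly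
Reagents that add atoms: none
Why: Dess–Martin oxidation of the allylic alcohol under buffered, base-free conditions gives the enone while the base-labile γ-stereocentre C2 is preserved.

Step 8
Reactants: 10 tert-butyl (5R)-5-(dimethoxymethyl)-3-oxocyclopent-1-ene-1-carboxylate; 11 methyl (2E)-4-bromo-3-methoxybut-2-enoate
Product: 13 tert-butyl (1R,2R)-2-(dimethoxymethyl)-5-[(2E)-2,4-dimethoxy-4-oxobut-2-en-1-yl]-1-methyl-4-oxocyclopentane-1-carboxylate (C5 epimers), via lithium enolate 12 (not isolated)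
Conditions: Me2CuLi (from MeLi and CuI), Et2O, −78 °C; then HMPA, 11, −78 → 0 °C
Reagents that add atoms: lithium dimethylcuprate [Li+].C[Cu-]C
Why: Gilman cuprate conjugate addition β to the ketone occurs anti to the C2 dimethoxymethyl group and so sets quaternary C1 (methyl trans to the C2 side chain), and the regiodefined enolate is then C-alkylated (SN2) at C12 by the allylic bromide, the C12 configuration being irrelevant because it is equilibrated in step 13.

Step 9
Reactants: 13 tert-butyl (1R,2R)-2-(dimethoxymethyl)-5-[(2E)-2,4-dimethoxy-4-oxobut-2-en-1-yl]-1-methyl-4-oxocyclopentane-1-carboxylate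
Product: 14 tert-butyl (1R,2R)-5-[(2E)-2,4-dimethoxy-4-oxobut-2-en-1-yl]-2-formyl-1-methyl-4-oxocyclopentane-1-carboxylate
Conditions: PPTS (cat.), acetone/H2O, 40 °C; used at once
Reagents that add atoms: water O
Why: Chemoselective acetal hydrolysis, since the acyclic dimethyl acetal cleaves under mild acid that leaves the push–pull β-methoxyacrylate and the tert-butyl ester intact.

Step 10
Reactants: 14 tert-butyl (1R,2R)-5-[(2E)-2,4-dimethoxy-4-oxobut-2-en-1-yl]-2-formyl-1-methyl-4-oxocyclopentane-1-carboxylate; 15 (2-carboxyethyl)triphenylphosphonium bromide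
Product: 16 tert-butyl (1R,2S)-2-[(1Z)-3-carboxyprop-1-en-1-yl]-5-[(2E)-2,4-dimethoxy-4-oxobut-2-en-1-yl]-1-methyl-4-oxocyclopentane-1-carboxylate
Conditions: 15, NaN(SiMe3)2 (2 equiv per 15), THF, 0 °C; then 14, −78 °C → rt; cold 0.5 M HCl work-up
Reagents that add atoms: none
Why: Wittig olefination with the unstabilised carboxylate-bearing ylide gives the (Z)-β,γ-unsaturated acid (the cis C3=C4 geometry needed in ring B), the aldehyde reacting far faster than the ketone at low temperature.

Step 11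
Reactants: 16 tert-butyl (1R,2S)-2-[(1Z)-3-carboxyprop-1-en-1-yl]-5-[(2E)-2,4-dimethoxy-4-oxobut-2-en-1-yl]-1-methyl-4-oxocyclopentane-1-carboxylate
Product: 17 tert-butyl (1R,2S)-5-[(2E)-2,4-dimethoxy-4-oxobut-2-en-1-yl]-2-[(1Z)-4-methoxy-4-oxobut-1-en-1-yl]-1-methyl-4-oxocyclopentane-1-carboxylate
Conditions: Me3SiCHN2, MeOH/PhMe, 0 °C
Reagents that add atoms: trimethylsilyldiazomethane C[Si](C)(C)C=[N+]=[N-]
Why: Diazoalkane esterification of the acid is base-free and so does not conjugate the β,γ-alkene.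

Step 12
Reactants: 17 tert-butyl (1R,2S)-5-[(2E)-2,4-dimethoxy-4-oxobut-2-en-1-yl]-2-[(1Z)-4-methoxy-4-oxobut-1-en-1-yl]-1-methyl-4-oxocyclopentane-1-carboxylate
Product: 19 1-tert-butyl 4-methyl (1R,2S)-2-[(1Z)-4-methoxy-4-oxobut-1-en-1-yl]-1-methyl-5-oxo-1,2,3,5,6,6a-hexahydropentalene-1,4-dicarboxylate (C6a epimers), via keto ester 18 (not isolated)
Conditions: 1 M HCl, THF, rt; then piperidine (cat.), AcOH (cat.), PhMe, reflux, Dean–Stark
Reagents that add atoms: water O
Why: Acid hydrolysis of the vinylogous carbonate unmasks the β-keto ester, whose intramolecular Knoevenagel condensation with the ring ketone closes ring D as a doubly activated alkylidene β-keto ester.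

Step 13
Reactants: 19 1-tert-butyl 4-methyl (1R,2S)-2-[(1Z)-4-methoxy-4-oxobut-1-en-1-yl]-1-methyl-5-oxo-1,2,3,5,6,6a-hexahydropentalene-1,4-dicarboxylate
Product: 20 (1R,2S,12R,13R)-A/B/D tricycle bearing C1 methyl and tert-butoxycarbonyl, C5 and C9 methoxycarbonyl and a C10 ketone (C5/C9 epimers)
Conditions: KOtBu (1.1 equiv), t-BuOH/THF, 0 °C → rt; AcOH quench
Reagents that add atoms: none
Why: Intramolecular Michael addition of the ester dienolate (α-carbon C5) to C13 from the face of the C2 tether closes ring B as a bicyclo[3.2.1]octene and sets quaternary C13, while C12 epimerises through the vinylogous enolate and only the epimer giving the cis-fused diquinane cyclises, the product being drained as its stable β-keto ester enolate.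

Step 14
Reactants: 20 tricyclic keto triester
Product: 21 (1R,2S,12R,13R)-A/B/D tricycle as 20 with C10 hydroxyl in place of the ketone (C5/C9/C10 epimers)
Conditions: NaBH4, MeOH, −20 °C
Reagents that add atoms: none
Why: Chemoselective borohydride reduction of the β-keto ester ketone leaves the three esters untouched.

Step 15
Reactants: 21 tricyclic hydroxy triester
Product: 22 (1R,2S,12R,13R)-A/B/D tricycle as 21 with C10 O-(phenoxythiocarbonyl)
Conditions: PhOC(S)Cl, pyridine, DMAP (cat.), CH2Cl2, rt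
Reagents that add atoms: O-phenyl carbonochloridothioate S=C(Cl)Oc1ccccc1
Why: Thioacylation of the secondary alcohol prepares the Barton–McCombie deoxygenation.

Step 16
Reactants: 22 tricyclic thionocarbonate
Product: 23 (1R,2S,12R,13S)-A/B/D tricycle bearing C1 methyl and tert-butoxycarbonyl and C5 and C9 methoxycarbonyl (C5/C9 epimers)
Conditions: Bu3SnH, AIBN (cat.), PhMe, 90 °C
Reagents that add atoms: none
Why: Barton–McCombie radical deoxygenation removes the C10 oxygen and leaves the ring alkene and esters intact.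

Step 17
Reactants: 23 tricyclic triester
Product: 24 (1R,2S,12R,13S)-A/B/D tricycle C1 carboxylic acid with C5 and C9 methoxycarbonyl
Conditions: TFA, CH2Cl2, 0 °C → rt
Reagents that add atoms: none
Why: Acidolysis (E1 loss of isobutene) cleaves only the tert-butyl ester at C1.

Step 18
Reactants: 24 tricyclic acid diester
Product: 25 (1R,2S,12R,13S)-A/B/D tricycle C1 carboxylic acid with C5 and C9 hydroxymethyl
Conditions: LiBH4, MeOH, THF, 0 → 40 °C; aqueous citric acid work-up
Reagents that add atoms: none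
Why: LiBH4 reduces the two methyl esters to primary alcohols (C6 and C8) while the lithium carboxylate at C1 is inert.

Step 19
Reactants: 25 tricyclic diol acid
Product: 26 methyl (1R,2S,12R,13S)-A/B/D-tricycle-1-carboxylate with C5 and C9 hydroxymethyl
Conditions: Me3SiCHN2, MeOH/PhMe, 0 °C
Reagents that add atoms: trimethylsilyldiazomethane C[Si](C)(C)C=[N+]=[N-]
Why: Diazoalkane esterification installs the target's hindered methyl ester without touching the diol.

Step 20
Reactants: 26 tricyclic diol methyl ester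
Product: 27 methyl (1R,2S,12R,13S)-A/B/D-tricycle-1-carboxylate with C5 and C9 formyl (C5/C9 epimers)
Conditions: Dess–Martin periodinane (2.2 equiv), NaHCO3, CH2Cl2, 0 °C; used crude
Reagents that add atoms: none
Why: Dess–Martin oxidation converts both primary alcohols into the 1,5-dialdehyde without over-oxidation.

Step 21
Reactants: 27 tricyclic dialdehyde; 28 3-methylbutanoic anhydride
Product: 30 CNP0315847.1 (1R,2S,8S,9R,12R,13S), via lactol 29 (not isolated)
Conditions: Et3N, DMAP (cat.), CH2Cl2, rt, 1 h; then 28, 0 °C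
Reagents that add atoms: none
Why: Base-mediated enolisation to the conjugated dienol and hemiacetalisation give the cis-fused lactol (C9 epimerises to the only configuration that can close ring C), and DMAP-catalysed acylation of the equilibrating anomers is expected, by analogy with 1-O-acyl iridoids, to give the pseudo-axial ester anti to the C9–C10 bond (C8 S).

**Compound list**

1 | tert-butyl acrylate | C=CC(=O)OC(C)(C)C | starting material
2 | tert-butyl 2-iodo-3-nitropropanoate (racemic) | CC(C)(C)OC(=O)C(I)C[N+](=O)[O-] | intermediate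
3 | tert-butyl (E)-3-nitroprop-2-enoate | CC(C)(C)OC(=O)/C=C/[N+](=O)[O-] | intermediate
4 | 2,5-dimethoxytetrahydrofuran | COC1CCC(OC)O1 | starting material
5 | butanedial (succinaldehyde) | O=CCCC=O | intermediate
6 | tert-butyl (2S,3S)-3-formyl-2-(nitromethyl)-5-oxopentanoate | CC(C)(C)OC(=O)[C@H](C[N+](=O)[O-])[C@@H](C=O)CC=O | intermediate (not isolated)
7 | tert-butyl (1S,2R,5R)-2-formyl-4-hydroxy-5-nitrocyclopentane-1-carboxylate (C4 epimers) | CC(C)(C)OC(=O)[C@H]1[C@H](C=O)CC(O)[C@@H]1[N+](=O)[O-] | intermediate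
8 | tert-butyl (1S,2R,5R)-2-(dimethoxymethyl)-4-hydroxy-5-nitrocyclopentane-1-carboxylate (C4 epimers) | CC(C)(C)OC(=O)[C@H]1[C@H](C(OC)OC)CC(O)[C@@H]1[N+](=O)[O-] | intermediate
9 | tert-butyl (5R)-5-(dimethoxymethyl)-3-hydroxycyclopent-1-ene-1-carboxylate (C3 epimers) | CC(C)(C)OC(=O)C1=CC(O)C[C@H]1C(OC)OC | intermediate
10 | tert-butyl (5R)-5-(dimethoxymethyl)-3-oxocyclopent-1-ene-1-carboxylate | CC(C)(C)OC(=O)C1=CC(=O)C[C@H]1C(OC)OC | intermediate
11 | methyl (2E)-4-bromo-3-methoxybut-2-enoate | CO/C(CBr)=C/C(=O)OC | starting material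
12 | lithium (3S,4R)-3-(tert-butoxycarbonyl)-4-(dimethoxymethyl)-3-methylcyclopent-1-en-1-olate | CC(C)(C)OC(=O)[C@]1(C)[C@H](C(OC)OC)CC(O[Li])=C1 | intermediate (not isolated)
13 | tert-butyl (1R,2R)-2-(dimethoxymethyl)-5-[(2E)-2,4-dimethoxy-4-oxobut-2-en-1-yl]-1-methyl-4-oxocyclopentane-1-carboxylate (C5 epimers) | CC(C)(C)OC(=O)[C@]1(C)[C@H](C(OC)OC)CC(=O)C1C/C(OC)=C\C(=O)OC | intermediate
14 | tert-butyl (1R,2R)-5-[(2E)-2,4-dimethoxy-4-oxobut-2-en-1-yl]-2-formyl-1-methyl-4-oxocyclopentane-1-carboxylate | CC(C)(C)OC(=O)[C@]1(C)[C@H](C=O)CC(=O)C1C/C(OC)=C\C(=O)OC | intermediate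
15 | (2-carboxyethyl)triphenylphosphonium bromide | OC(=O)CC[P+](c1ccccc1)(c1ccccc1)c1ccccc1.[Br-] | starting material
16 | tert-butyl (1R,2S)-2-[(1Z)-3-carboxyprop-1-en-1-yl]-5-[(2E)-2,4-dimethoxy-4-oxobut-2-en-1-yl]-1-methyl-4-oxocyclopentane-1-carboxylate | CC(C)(C)OC(=O)[C@]1(C)[C@H](/C=C\CC(=O)O)CC(=O)C1C/C(OC)=C\C(=O)OC | intermediate
17 | tert-butyl (1R,2S)-5-[(2E)-2,4-dimethoxy-4-oxobut-2-en-1-yl]-2-[(1Z)-4-methoxy-4-oxobut-1-en-1-yl]-1-methyl-4-oxocyclopentane-1-carboxylate | CC(C)(C)OC(=O)[C@]1(C)[C@H](/C=C\CC(=O)OC)CC(=O)C1C/C(OC)=C\C(=O)OC | intermediate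
18 | tert-butyl (1R,2S)-5-(4-methoxy-2,4-dioxobutyl)-2-[(1Z)-4-methoxy-4-oxobut-1-en-1-yl]-1-methyl-4-oxocyclopentane-1-carboxylate | CC(C)(C)OC(=O)[C@]1(C)[C@H](/C=C\CC(=O)OC)CC(=O)C1CC(=O)CC(=O)OC | intermediate (not isolated)
19 | 1-tert-butyl 4-methyl (1R,2S)-2-[(1Z)-4-methoxy-4-oxobut-1-en-1-yl]-1-methyl-5-oxo-1,2,3,5,6,6a-hexahydropentalene-1,4-dicarboxylate (C6a epimers) | CC(C)(C)OC(=O)[C@]1(C)[C@H](/C=C\CC(=O)OC)CC2=C(C(=O)OC)C(=O)CC12 | intermediate
20 | (1R,2S,12R,13R)-A/B/D tricycle: C1 Me and CO2t-Bu, C5 CO2Me, C9 CO2Me, C10 ketone (C5/C9 epimers) | CC(C)(C)OC(=O)[C@]1(C)[C@@H]2C=CC(C(=O)OC)[C@]3(C2)C(C(=O)OC)C(=O)C[C@@H]13 | intermediate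
21 | (1R,2S,12R,13R)-A/B/D tricycle: as 20 with C10 OH (epimers) | CC(C)(C)OC(=O)[C@]1(C)[C@@H]2C=CC(C(=O)OC)[C@]3(C2)C(C(=O)OC)C(O)C[C@@H]13 | intermediate
22 | (1R,2S,12R,13R)-A/B/D tricycle: as 21 with C10 OC(=S)OPh | CC(C)(C)OC(=O)[C@]1(C)[C@@H]2C=CC(C(=O)OC)[C@]3(C2)C(C(=O)OC)C(OC(=S)Oc4ccccc4)C[C@@H]13 | intermediate
23 | (1R,2S,12R,13S)-A/B/D tricycle: C1 Me and CO2t-Bu, C5 CO2Me, C9 CO2Me (C5/C9 epimers) | CC(C)(C)OC(=O)[C@]1(C)[C@@H]2C=CC(C(=O)OC)[C@]3(C2)C(C(=O)OC)CC[C@@H]13 | intermediate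
24 | (1R,2S,12R,13S)-A/B/D tricycle: C1 Me and CO2H, C5 CO2Me, C9 CO2Me | OC(=O)[C@]1(C)[C@@H]2C=CC(C(=O)OC)[C@]3(C2)C(C(=O)OC)CC[C@@H]13 | intermediate
25 | (1R,2S,12R,13S)-A/B/D tricycle: C1 Me and CO2H, C5 CH2OH, C9 CH2OH | OC(=O)[C@]1(C)[C@@H]2C=CC(CO)[C@]3(C2)C(CO)CC[C@@H]13 | intermediate
26 | (1R,2S,12R,13S)-A/B/D tricycle: C1 Me and CO2Me, C5 CH2OH, C9 CH2OH | COC(=O)[C@]1(C)[C@@H]2C=CC(CO)[C@]3(C2)C(CO)CC[C@@H]13 | intermediate
27 | (1R,2S,12R,13S)-A/B/D tricycle: C1 Me and CO2Me, C5 CHO, C9 CHO (C5/C9 epimers) | COC(=O)[C@]1(C)[C@@H]2C=CC(C=O)[C@]3(C2)C(C=O)CC[C@@H]13 | intermediate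
28 | 3-methylbutanoic anhydride | CC(C)CC(=O)OC(=O)CC(C)C | starting material
29 | (1R,2S,8R,9R,12R,13S)-lactol: target tetracycle with C8 OH (drawn as the major anomer) | COC(=O)[C@]1(C)[C@@H]2C=CC3=CO[C@@H](O)[C@@H]4CC[C@@H]1[C@]34C2 | intermediate (not isolated)
30 | CNP0315847.1: (1R,2S,8S,9R,12R,13S) tetracyclic C8 3-methylbutanoate, C1 methyl ester | COC(=O)[C@]1(C)[C@@H]2C=CC3=CO[C@@H](OC(=O)CC(C)C)[C@@H]4CC[C@@H]1[C@]34C2 | target

**Totals and risks**

Total step count: 21. Longest linear sequence: 20 steps (steps 1, 2 and 4–21); step 3 is a one-step side branch.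

Three steps most likely to fail:

Step 8 (cuprate addition then alkylation of a hindered enolate next to the new quaternary C1). The copper/lithium enolate may alkylate sluggishly or undergo proton transfer. Fallback, setting out from 10 and coming back at 13: run the cuprate addition with Me3SiCl present (Me2CuLi, Me3SiCl, Et2O, −78 °C) and isolate tert-butyl (1S,5R)-5-(dimethoxymethyl)-1-methyl-3-[(trimethylsilyl)oxy]cyclopent-2-ene-1-carboxylate F1. Then release a copper- and lithium-free ammonium enolate from F1 with anhydrous BnMe3NF in THF in the presence of 11, so that the regiodefined "naked" enolate is alkylated at C12 to give 13.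

Step 13 (intramolecular Michael addition creating quaternary C13 and the bridged ring). The ester donor is much less acidic than the γ-protons of the acceptor, so isomerisation may outrun cyclisation. Fallback, setting out from 14 and coming back at 20, replacing the enolate donor by an aldehyde dienamine:
- Wittig reaction of 14 with the ylide from [2-(1,3-dioxolan-2-yl)ethyl]triphenylphosphonium bromide and NaN(SiMe3)2 gives the (Z)-alkenyl dioxolane F2.
- 1 M HCl in THF unmasks both the aldehyde and the β-keto ester to give keto ester aldehyde F3.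
- Pyrrolidine/AcOH in toluene first effects the Knoevenagel closure to the bicyclic enone aldehyde F4 and then, through the dienamine of the aldehyde, the intramolecular Michael addition to the tricyclic aldehyde F5.
- Pinnick oxidation (NaClO2, NaH2PO4, 2-methyl-2-butene) gives the carboxylic acid F6, and Me3SiCHN2 returns 20.

Step 21 (lactol formation against the conjugated enal–aldehyde tautomer, and anomeric selectivity of the acylation).

**Further compounds**

F1 | step 8 | tert-butyl (1S,5R)-5-(dimethoxymethyl)-1-methyl-3-[(trimethylsilyl)oxy]cyclopent-2-ene-1-carboxylate | CC(C)(C)OC(=O)[C@]1(C)[C@H](C(OC)OC)CC(O[Si](C)(C)C)=C1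
F2 | step 13 | tert-butyl (1R,2S)-5-[(2E)-2,4-dimethoxy-4-oxobut-2-en-1-yl]-2-[(1Z)-3-(1,3-dioxolan-2-yl)prop-1-en-1-yl]-1-methyl-4-oxocyclopentane-1-carboxylate | CC(C)(C)OC(=O)[C@]1(C)[C@H](/C=C\CC2OCCO2)CC(=O)C1C/C(OC)=C\C(=O)OC
F3 | step 13 | tert-butyl (1R,2S)-5-(4-methoxy-2,4-dioxobutyl)-1-methyl-4-oxo-2-[(1Z)-4-oxobut-1-en-1-yl]cyclopentane-1-carboxylate | CC(C)(C)OC(=O)[C@]1(C)[C@H](/C=C\CC=O)CC(=O)C1CC(=O)CC(=O)OC
F4 | step 13 | 1-tert-butyl 4-methyl (1R,2S)-1-methyl-5-oxo-2-[(1Z)-4-oxobut-1-en-1-yl]-1,2,3,5,6,6a-hexahydropentalene-1,4-dicarboxylate | CC(C)(C)OC(=O)[C@]1(C)[C@H](/C=C\CC=O)CC2=C(C(=O)OC)C(=O)CC12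
F5 | step 13 | (1R,2S,12R,13R)-A/B/D tricycle: C1 Me and CO2t-Bu, C5 CHO, C9 CO2Me, C10 ketone | CC(C)(C)OC(=O)[C@]1(C)[C@@H]2C=CC(C=O)[C@]3(C2)C(C(=O)OC)C(=O)C[C@@H]13
F6 | step 13 | (1R,2S,12R,13R)-A/B/D tricycle: C1 Me and CO2t-Bu, C5 CO2H, C9 CO2Me, C10 ketone | CC(C)(C)OC(=O)[C@]1(C)[C@@H]2C=CC(C(=O)O)[C@]3(C2)C(C(=O)OC)C(=O)C[C@@H]13
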